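## Retrosynthetic overview

1. Ring C is closed last. The C2–O1 bond comes from a catalyst-controlled oxa-Michael closure of a 2',4',6'-trihydroxychalcone, and this closure sets 2S.
2. Ring A is made just before it, in the same flask, by C-6→C-1 Claisen cyclisation and aromatisation of a linear cinnamoyl triketide ester. That ester is stored as its lactone, a 6-(cinnamoylmethyl)-4-hydroxy-2-pyranone, so no phloroglucinol building block is used.
3. The pyranone comes from a C–C bond between the 6-methyl carbon of triacetic acid lactone (as its dianion) and a ring B Weinreb cinnamamide.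
4. The cinnamamide comes from Wittig olefination of 5-geranyl-2-hydroxy-4-methoxybenzaldehyde. The aryl–geranyl bond comes from Stille coupling of the 5-bromo aldehyde.
5. Ring order: ring B is purchased, then ring A, then ring C.

Assumption: the quinine- or quinidine-derived thiourea is taken as whichever pseudoenantiomer delivers Si-face attack at C-β (2S).

## Route

**Step 1**
Reactants: 1 geranyl bromide [(2E)-1-bromo-3,7-dimethylocta-2,6-diene]
Product: 2 tributyl[(2E)-3,7-dimethylocta-2,6-dien-1-yl]stannane
Conditions: Bu3SnH, LiN(iPr)2, THF, 0 °C, 30 min; then 1, −78 °C → rt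
Reagents that add atoms: tributyltin hydride, CCCC[SnH](CCCC)CCCC
Why: SN2 alkylation of a stannyl anion, in which the soft Bu3Sn anion attacks the primary allylic carbon of 1 at −78 °C without allylic transposition, so the E-olefin is carried over unchanged.

**Step 2**
Reactants: 2 tributyl(geranyl)stannane; 3 5-bromo-2-hydroxy-4-methoxybenzaldehyde
Product: 4 5-[(2E)-3,7-dimethylocta-2,6-dien-1-yl]-2-hydroxy-4-methoxybenzaldehyde
Conditions: Pd(PPh3)4 (5 mol %), 2 (1.5 equiv), DMF, degassed, 100 °C, 12 h
Reagents that add atoms: none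
Why: Stille cross-coupling, in which zerovalent palladium inserts into the C–Br bond of 3, the allylstannane transmetalates and reductive elimination at the unhindered CH2 terminus gives the linear E-geranyl arene under neutral conditions that spare the free phenol and the aldehyde.

**Step 3**
Reactants: 4 5-geranyl-2-hydroxy-4-methoxybenzaldehyde; 5 N-methoxy-N-methyl-2-(triphenyl-λ5-phosphanylidene)acetamide
Product: 6 (2E)-3-{5-[(2E)-3,7-dimethylocta-2,6-dien-1-yl]-2-hydroxy-4-methoxyphenyl}-N-methoxy-N-methylprop-2-enamide
Conditions: 5 (1.2 equiv), CH2Cl2, rt, 16 h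
Reagents that add atoms: none
Why: Wittig olefination with a stabilised ylide is E-selective, needs no base and tolerates the free ortho-phenol, and the E-geometry rules out lactonisation to the coumarin.

**Step 4**
Reactants: 6 ring B Weinreb cinnamamide; 7 triacetic acid lactone (4-hydroxy-6-methyl-2H-pyran-2-one)
Product: 8 6-[(3E)-4-{5-[(2E)-3,7-dimethylocta-2,6-dien-1-yl]-2-hydroxy-4-methoxyphenyl}-2-oxobut-3-en-1-yl]-4-hydroxy-2H-pyran-2-one
Conditions: 7 (3.5 equiv), LiN(iPr)2 (7.0 equiv), THF, −78 °C, 1 h; add 6, −78 → 0 °C, 3 h; 1 M aq HCl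
Reagents that add atoms: none
Why: Claisen-type C-acylation of a dianion, in which the 4-O,6-CH2 dianion of 7 reacts at its terminal carbon, the excess absorbs the phenol proton of 6, the chelated Weinreb tetrahedral intermediate blocks over-addition, and 1,2-attack is favoured because the electron-rich aryl group deactivates the β-carbon.

**Step 5** (key step: ring A and ring C form in one telescoped operation)
Reactants: 8 cinnamoylmethyl-4-hydroxy-2-pyranone
Product: 11 Kuwanon U [(2S)-2-{5-[(2E)-3,7-dimethylocta-2,6-dien-1-yl]-2-hydroxy-4-methoxyphenyl}-5,7-dihydroxy-2,3-dihydro-4H-chromen-4-one], via triketo ester 9 (not isolated), via chalcone 10 (not isolated)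
Conditions: Mg(OMe)2 (6 equiv) in MeOH, reflux, 8 h, N2; 0 °C, PhCl, 1 M aq HCl to pH 4, phase cut, Na2SO4, dark, no concentration; then the N-[3,5-bis(trifluoromethyl)phenyl]thiourea of 9-amino-9-deoxy-epi-quinine or -epi-quinidine (10 mol %, of the sense that gives (2S)-11), 4 Å MS, PhCl, −20 °C, 72 h; silica plug
Reagents that add atoms: magnesium methoxide, [Mg+2].[O-]C.[O-]C (its methoxy group sits only in 9)
Why: Proposed new method: Mg(OMe)2 opens the 2-pyranone to the magnesium-chelated methyl 3,5,7-trioxo ester 9, whose ketones are all masked as enolates so that only C-6→C-1 Claisen acylation remains and aromatisation to the phloroglucinol ring A of chalcone 10 drives it (closest known reaction type: biomimetic magnesium methoxide cyclisation of 6-(2-oxoalkyl)-4-hydroxy-2-pyranones to acylphloroglucinols); the poly-phenoxide stays open until the cold acid quench, and the bifunctional cinchona thiourea then binds the enone carbonyl through its NH groups while its quinuclidine deprotonates one of the two equivalent ortho-hydroxyls and guides it onto the Si face of C-β, closing ring C with 2S configuration (closest known reaction type: cinchona-catalysed intramolecular oxa-Michael addition of 2'-hydroxychalcones and o-enoylphenols).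

## Compound list

1 | geranyl bromide | BrC/C=C(\C)CCC=C(C)C | starting material
2 | tributyl[(2E)-geranyl]stannane | CCCC[Sn](CCCC)(CCCC)C/C=C(\C)CCC=C(C)C | intermediate
3 | 5-bromo-2-hydroxy-4-methoxybenzaldehyde | COc1cc(O)c(C=O)cc1Br | starting material
4 | 5-[(2E)-geranyl]-2-hydroxy-4-methoxybenzaldehyde | COc1cc(O)c(C=O)cc1C/C=C(\C)CCC=C(C)C | intermediate
5 | N-methoxy-N-methyl-2-(triphenylphosphanylidene)acetamide | CON(C)C(=O)C=P(c1ccccc1)(c1ccccc1)c1ccccc1 | starting material
6 | (E)-Weinreb cinnamamide of ring B | COc1cc(O)c(/C=C/C(=O)N(C)OC)cc1C/C=C(\C)CCC=C(C)C | intermediate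
7 | triacetic acid lactone | CC1=CC(O)=CC(=O)O1 | starting material
8 | 6-[(3E)-4-aryl-2-oxobut-3-enyl]-4-hydroxy-2H-pyran-2-one (aryl = 5-geranyl-2-hydroxy-4-methoxyphenyl) | COc1cc(O)c(/C=C/C(=O)CC2=CC(O)=CC(=O)O2)cc1C/C=C(\C)CCC=C(C)C | intermediate
9 | methyl (8E)-9-(5-geranyl-2-hydroxy-4-methoxyphenyl)-3,5,7-trioxonon-8-enoate (present as magnesium enolate) | COC(=O)CC(=O)CC(=O)CC(=O)/C=C/c1cc(C/C=C(\C)CCC=C(C)C)c(OC)cc1O | intermediate
10 | (E)-5-geranyl-2,2',4',6'-tetrahydroxy-4-methoxychalcone | O=C(/C=C/c1cc(C/C=C(\C)CCC=C(C)C)c(OC)cc1O)c1c(O)cc(O)cc1O | intermediate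
11 | Kuwanon U, (2S) | COc1cc(O)c([C@@H]2CC(=O)c3c(O)cc(O)cc3O2)cc1C/C=C(\C)CCC=C(C)C | target

## Step count and risks

Total steps: 5. Longest linear sequence: 5 (1 → 2 → 4 → 6 → 8 → 11).

**Step 5 is most at risk.**
- The magnesium methoxide stage may divert to aldol-mode cyclisation or to retro-Claisen cleavage.
- Part of the chalcone may close without control before the catalyst is added.
- The ee on an unprotected tetrahydroxychalcone is untested.
- The fallback sets out from 8 and comes back at 11. The magnesium methoxide cyclisation is run as before, and the chalcone is then left to close without control (NaOAc, EtOH, reflux) to racemic Kuwanon U F1. This is resolved kinetically by asymmetric transfer hydrogenation (Cp*RhCl[(R,R)-TsDPEN], HCO2H/Et3N, EtOAc, rt, stopped near 50 % conversion). The 2R enantiomer is reduced to the cis-(2R,4R)-flavan-4-ol F2, which is removed by chromatography, and unreacted 11 is recovered. The yield of this fallback cannot exceed 50 %.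

**Step 4 is second.**
- The phenoxide-bearing, electron-rich Weinreb amide may be too poor an acylating agent.
- Some 1,4-addition may intrude.
- The fallback sets out from 4 and comes back at 8, replacing acylation by aldol addition and oxidation. Wittig reaction of 4 with Ph3P=CHCHO gives the (E)-cinnamaldehyde F3. The dianion of 7 adds 1,2 to this far more electrophilic carbonyl to give the racemic allylic alcohol F4. MnO2 in CH2Cl2 oxidises that alcohol to 8.

**Step 2 is third.**
- The acidic phenol may protodestannylate 2 at 100 °C.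
- γ-Coupling or E/Z erosion may occur through the allylpalladium intermediate.
- The fallback sets out from 1 and comes back at 4 without any cross-coupling. The phenoxide of purchased 2,4-dihydroxybenzaldehyde is C-alkylated with 1 (KOH, MeOH/H2O, 0 °C → rt) to give 5-geranyl-2,4-dihydroxybenzaldehyde F5, which is separated from the 3-isomer and the O-ethers. The non-chelated 4-hydroxyl is then methylated selectively (MeI 1.0 equiv, K2CO3, acetone) to give 4.

## Further compounds

F1 | step 5 | racemic Kuwanon U | COc1cc(O)c(C2CC(=O)c3c(O)cc(O)cc3O2)cc1C/C=C(\C)CCC=C(C)C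
F2 | step 5 | cis-(2R,4R)-flavan-4-ol from the 2R enantiomer | COc1cc(O)c([C@H]2C[C@@H](O)c3c(O)cc(O)cc3O2)cc1C/C=C(\C)CCC=C(C)C
F3 | step 4 | (E)-3-(5-geranyl-2-hydroxy-4-methoxyphenyl)prop-2-enal | COc1cc(O)c(/C=C/C=O)cc1C/C=C(\C)CCC=C(C)C
F4 | step 4 | 6-[(3E)-4-aryl-2-hydroxybut-3-enyl]-4-hydroxy-2H-pyran-2-one, racemic carbinol | COc1cc(O)c(/C=C/C(O)CC2=CC(O)=CC(=O)O2)cc1C/C=C(\C)CCC=C(C)C
F5 | step 2 | 5-[(2E)-geranyl]-2,4-dihydroxybenzaldehyde | O=Cc1cc(C/C=C(\C)CCC=C(C)C)c(O)cc1O
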